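**Retrosynthetic overview**
1. The strategy rests on ring A: C2 carries OH, C3 the CH2OH carbon and C4 OMe, between the ester carbon C1 and, past C5–H, the C6 methyl. A phenol with an ortho carbon substituent and a meta alkoxy group is the pattern a vinylketene and an alkoxyalkyne assemble in one operation.
2. Endgame: target 23 ⇐ fluoride desilylation ⇐ hydrogenolysis of the two ring B benzyl groups ⇐ protected depside 21.
3. Key disconnection: ring A of 21 is cut at C2–C3, C4–C5 and C1–C2 (the Wolff shift also makes C5–C6). This gives diazo ketone 12, which already carries the depside ester to ring B, and ynol ether 16. Ring B is bought as an arene; ring A is the only ring built and is built last.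
4. 12 ⇐ diazo transfer ⇐ enone ester 10 ⇐ Wittig reaction of butane-2,3-dione with the ylide from ring B phenol 6 and Ph3P=C=C=O; 6 ⇐ 2,5-dimethylresorcinol by carboxylation and allyl/benzyl protection steps.
5. 16 ⇐ chloroacetaldehyde dimethyl acetal via lithium methoxyacetylide, formaldehyde and silylation.

Key step: step 10

Remark on the chemistry: the target has no stereocenter, so the only configurational element is the (E) alkene of 10–12. Ring A locants: C1 ester carbon, C2 OH, C3 CH2OH, C4 OMe, C5 H, C6 CH3. Ring B locants: C1 CO2H, C2 OH, C3 CH3, C4 O-acyl, C5 H, C6 CH3. Ar = 3-(benzyloxy)-4-[(benzyloxy)carbonyl]-2,5-dimethylphenyl, the protected ring B bonded through its C4 oxygen.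

**Route**

Step 1
Reactants: 1 2,5-dimethylresorcinol
Product: 2 2,4-dihydroxy-3,6-dimethylbenzoic acid
Conditions: KHCO3 (5 equiv), CO2 (1 atm), glycerol, 120 °C; then cold 2 M HCl to pH 2
Reagents that add atoms: carbon dioxide, O=C=O
Why: Kolbe–Schmitt carboxylation of the potassium phenoxide goes ortho to a hydroxyl; the position between the hydroxyls is blocked by methyl and the two open positions are equivalent, so one acid should form, and cold acidification limits decarboxylation.

Step 2
Reactants: 2 2,4-dihydroxy-3,6-dimethylbenzoic acid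
Product: 3 benzyl 2,4-dihydroxy-3,6-dimethylbenzoate
Conditions: BnBr (1.05 equiv), KHCO3, DMF, rt
Reagents that add atoms: benzyl bromide, BrCc1ccccc1
Why: Bicarbonate ionizes only the carboxylic acid, so SN2 O-alkylation of the carboxylate should give the benzyl ester and leave both phenols free.

Step 3
Reactants: 3 benzyl 2,4-dihydroxy-3,6-dimethylbenzoate
Product: 4 benzyl 2-hydroxy-3,6-dimethyl-4-(prop-2-enyloxy)benzoate
Conditions: allyl bromide (1.1 equiv), K2CO3, acetone, reflux
Reagents that add atoms: allyl bromide, C=CCBr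
Why: Williamson etherification should take the more acidic, unchelated C4 hydroxyl, because the C2 hydroxyl is hydrogen-bonded to the ester carbonyl and flanked by the C3 methyl.

Step 4
Reactants: 4 benzyl 2-hydroxy-3,6-dimethyl-4-(prop-2-enyloxy)benzoate
Product: 5 benzyl 2-(benzyloxy)-3,6-dimethyl-4-(prop-2-enyloxy)benzoate
Conditions: BnBr (1.5 equiv), K2CO3, DMF, 70 °C
Reagents that add atoms: benzyl bromide, BrCc1ccccc1
Why: Williamson etherification of the remaining chelated phenol needs only more forcing conditions, under which the allyl ether and the benzyl ester are inert.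

Step 5
Reactants: 5 benzyl 2-(benzyloxy)-3,6-dimethyl-4-(prop-2-enyloxy)benzoate
Product: 6 benzyl 2-(benzyloxy)-4-hydroxy-3,6-dimethylbenzoate (ring B phenol, ArOH)
Conditions: Pd(PPh3)4 (2 mol %), morpholine (3 equiv), THF, rt
Reagents that add atoms: none
Why: Tsuji–Trost deallylation, in which zerovalent palladium ionizes the allyl aryl ether to an allylpalladium complex that morpholine intercepts, should free the C4 phenol without touching either benzyl group.

Step 6
Reactants: 6 benzyl 2-(benzyloxy)-4-hydroxy-3,6-dimethylbenzoate; 7 (triphenylphosphoranylidene)ketene; 8 butane-2,3-dione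
Product: 10 Ar (E)-3-methyl-4-oxopent-2-enoate, via aryl ester ylide 9 (not isolated)
Conditions: 7 (1.05 equiv), toluene, 60 °C until 6 is consumed; then 8 (3 equiv), 60 °C
Reagents that add atoms: none
Why: The phenol adds across the C=C bond of the cumulated ylide to give the stabilized ester ylide 9, whose Wittig reaction with one carbonyl of the symmetrical, activated diketone should give mainly the (E) enoate (ester trans to acetyl) as is usual for stabilized ylides; the excess of 8 suppresses a second olefination.

Step 7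
Reactants: 10 Ar (E)-3-methyl-4-oxopent-2-enoate
Product: 12 Ar (E)-5-diazo-3-methyl-4-oxopent-2-enoate, via trifluoroacetyl ketone 11 (not isolated)
Conditions: LiN(SiMe3)2 (1.1 equiv), THF, −78 °C; CF3CO2CH2CF3 (1.2 equiv), −78 °C; 5% aq HCl wash; then MsN3 (1.5 equiv), Et3N (1.5 equiv), H2O (1 equiv), MeCN, rt
Reagents that add atoms: methanesulfonyl azide, CS(=O)(=O)N=[N+]=[N-]
Why: Detrifluoroacetylative diazo transfer: the kinetic enolate of the methyl ketone is trifluoroacetylated, and the activated methylene of 11 then takes the diazo group from the sulfonyl azide and loses the trifluoroacetyl group as its sulfonamide; this is the standard way to make alkenyl diazomethyl ketones and should leave the aryl ester and the alkene geometry alone.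

Step 8
Reactants: 13 2-chloro-1,1-dimethoxyethane (chloroacetaldehyde dimethyl acetal)
Product: 15 3-methoxyprop-2-yn-1-ol, via lithium methoxyacetylide 14 (not isolated)
Conditions: Et2NH, n-BuLi, THF, 0 °C (gives LiNEt2, 3.1 equiv); 13, 0 °C; (CH2O)n (1.5 equiv), 0 °C to rt; H2O quench; base-washed glassware
Reagents that add atoms: paraformaldehyde (formaldehyde unit), C=O
Why: Two amide-induced eliminations (methanol, then HCl) give methoxyacetylene, a third equivalent of amide metallates it, and 1,2-addition of the acetylide to formaldehyde should give the propargylic alcohol, which is kept away from acid.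

Step 9
Reactants: 15 3-methoxyprop-2-yn-1-ol
Product: 16 tert-butyl[(3-methoxyprop-2-yn-1-yl)oxy]dimethylsilane
Conditions: TBSCl (1.1 equiv), imidazole (2.2 equiv), CH2Cl2, 0 °C
Reagents that add atoms: tert-butyldimethylsilyl chloride, CC(C)(C)[Si](C)(C)Cl
Why: Imidazole-promoted silylation of the primary alcohol runs under basic conditions that the acid-sensitive ynol ether should tolerate.

Step 10
Reactants: 12 Ar (E)-5-diazo-3-methyl-4-oxopent-2-enoate; 16 tert-butyl[(3-methoxyprop-2-yn-1-yl)oxy]dimethylsilane
Product: 21 Ar 3-({[tert-butyl(dimethyl)silyl]oxy}methyl)-2-hydroxy-4-methoxy-6-methylbenzoate (protected depside), via vinylketene 17 (not isolated), via 4-vinylcyclobutenone 18 (not isolated), via dienylketene 19 (not isolated), via cyclohexadienone 20 (not isolated)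
Conditions: 16 (1.5 equiv), degassed ClCH2CH2Cl, hν (350 nm lamps, Pyrex), rt; then 80 °C in the dark
Reagents that add atoms: none
Why: Irradiation expels N2 from 12 and the alkenyl group shifts to the former diazo carbon (photochemical Wolff rearrangement, making C5–C6) to give the acceptor-substituted vinylketene 17; ynol ether 16 attacks the ketene carbonyl carbon through its silyloxymethyl-bearing carbon in a [2+2] cycloaddition (C2–C3 and C4–C5) to give cyclobutenone 18. Heating opens 18 by four-electron electrocyclic cleavage to dienylketene 19, which closes ring A by a thermal six-electron disrotatory electrocyclization between the ketene carbon and the ester-bearing alkene terminus (C1–C2), and cyclohexadienone 20 tautomerizes to the C2 phenol. This is the diazo ketone form of the Danheiser benzannulation, established for alkenyl diazomethyl ketones with alkoxyalkynes; the ester at the alkene terminus is the one departure from the usual substrates and should make 17 more electrophilic toward 16. No stereocenter is formed. The step needs the regiochemistry of the [2+2] addition, which the donor oxygen of 16 fixes (methoxy carbon meta, silyloxymethyl carbon ortho to the new phenol), with ring closure at the ketene alpha carbon as in a normal ketene cycloaddition. It also needs the (E) alkene to persist so that the ketene cannot close onto the ester carbonyl oxygen; 350 nm light excites the diazo enone and not the aryl ester, which avoids a photo-Fries shift.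

Step 11
Reactants: 21 protected depside
Product: 22 4-{[3-({[tert-butyl(dimethyl)silyl]oxy}methyl)-2-hydroxy-4-methoxy-6-methylbenzoyl]oxy}-2-hydroxy-3,6-dimethylbenzoic acid
Conditions: H2 (1 atm), 10% Pd/C, EtOAc, rt, stopped after uptake of 2 equiv H2
Reagents that add atoms: none
Why: Hydrogenolysis should cleave the benzyl ester and the aryl benzyl ether quickly, while the aryl ester and the hindered ring A silyl ether, whose benzylic C–O bond reacts far more slowly in neutral ethyl acetate, should survive.

Step 12
Reactants: 22 silyl-protected depside acid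
Product: 23 3-alpha-hydroxybarbatic acid, 2-hydroxy-4-{[2-hydroxy-3-(hydroxymethyl)-4-methoxy-6-methylbenzoyl]oxy}-3,6-dimethylbenzoic acid
Conditions: HF·pyridine, pyridine, THF, 0 °C to rt
Reagents that add atoms: none
Why: Fluoride-induced desilylation is driven by Si–F bond formation, and the buffered, weakly acidic medium should leave the depside ester intact and avoid ionization of the o-hydroxybenzyl alcohol to a quinone methide.

**Compound list**
1 | 2,5-dimethylresorcinol | Cc1cc(O)c(C)c(O)c1 | starting material
2 | 2,4-dihydroxy-3,6-dimethylbenzoic acid | Cc1cc(O)c(C)c(O)c1C(=O)O | intermediate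
3 | benzyl 2,4-dihydroxy-3,6-dimethylbenzoate | Cc1cc(O)c(C)c(O)c1C(=O)OCc1ccccc1 | intermediate
4 | benzyl 2-hydroxy-3,6-dimethyl-4-(prop-2-enyloxy)benzoate | C=CCOc1cc(C)c(C(=O)OCc2ccccc2)c(O)c1C | intermediate
5 | benzyl 2-(benzyloxy)-3,6-dimethyl-4-(prop-2-enyloxy)benzoate | C=CCOc1cc(C)c(C(=O)OCc2ccccc2)c(OCc2ccccc2)c1C | intermediate
6 | benzyl 2-(benzyloxy)-4-hydroxy-3,6-dimethylbenzoate (ArOH) | Cc1cc(O)c(C)c(OCc2ccccc2)c1C(=O)OCc1ccccc1 | intermediate
7 | (triphenylphosphoranylidene)ketene | O=C=C=P(c1ccccc1)(c1ccccc1)c1ccccc1 | starting material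
8 | butane-2,3-dione | CC(=O)C(C)=O | starting material
9 | Ar (triphenylphosphoranylidene)acetate (aryl ester ylide) | O=C(C=P(c1ccccc1)(c1ccccc1)c1ccccc1)Oc1cc(C)c(C(=O)OCc2ccccc2)c(OCc2ccccc2)c1C | intermediate
10 | Ar (E)-3-methyl-4-oxopent-2-enoate | CC(=O)/C(C)=C/C(=O)Oc1cc(C)c(C(=O)OCc2ccccc2)c(OCc2ccccc2)c1C | intermediate
11 | Ar (E)-7,7,7-trifluoro-3-methyl-4,6-dioxohept-2-enoate | O=C(CC(=O)/C(C)=C/C(=O)Oc1cc(C)c(C(=O)OCc2ccccc2)c(OCc2ccccc2)c1C)C(F)(F)F | intermediate
12 | Ar (E)-5-diazo-3-methyl-4-oxopent-2-enoate | [N-]=[N+]=CC(=O)/C(C)=C/C(=O)Oc1cc(C)c(C(=O)OCc2ccccc2)c(OCc2ccccc2)c1C | intermediate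
13 | 2-chloro-1,1-dimethoxyethane | COC(CCl)OC | starting material
14 | lithium methoxyacetylide | [Li]C#COC | intermediate
15 | 3-methoxyprop-2-yn-1-ol | COC#CCO | intermediate
16 | tert-butyl[(3-methoxyprop-2-yn-1-yl)oxy]dimethylsilane | COC#CCO[Si](C)(C)C(C)(C)C | intermediate
17 | Ar (E)-3-methyl-5-oxopenta-2,4-dienoate (vinylketene) | O=C=C/C(C)=C/C(=O)Oc1cc(C)c(C(=O)OCc2ccccc2)c(OCc2ccccc2)c1C | intermediate
18 | Ar (E)-3-[3-({[tert-butyl(dimethyl)silyl]oxy}methyl)-2-methoxy-4-oxocyclobut-2-en-1-yl]but-2-enoate, racemic | COC1=C(CO[Si](C)(C)C(C)(C)C)C(=O)C1/C(C)=C/C(=O)Oc1cc(C)c(C(=O)OCc2ccccc2)c(OCc2ccccc2)c1C | intermediate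
19 | Ar (2E,4E)-6-({[tert-butyl(dimethyl)silyl]oxy}methyl)-5-methoxy-3-methyl-7-oxohepta-2,4,6-trienoate (dienylketene) | O=C=C(CO[Si](C)(C)C(C)(C)C)/C(OC)=C\C(C)=C\C(=O)Oc1cc(C)c(C(=O)OCc2ccccc2)c(OCc2ccccc2)c1C | intermediate
20 | Ar 3-({[tert-butyl(dimethyl)silyl]oxy}methyl)-4-methoxy-6-methyl-2-oxocyclohexa-3,5-diene-1-carboxylate, racemic | COC1=C(CO[Si](C)(C)C(C)(C)C)C(=O)C(C(=O)Oc2cc(C)c(C(=O)OCc3ccccc3)c(OCc3ccccc3)c2C)C(C)=C1 | intermediate
21 | Ar 3-({[tert-butyl(dimethyl)silyl]oxy}methyl)-2-hydroxy-4-methoxy-6-methylbenzoate | COc1cc(C)c(C(=O)Oc2cc(C)c(C(=O)OCc3ccccc3)c(OCc3ccccc3)c2C)c(O)c1CO[Si](C)(C)C(C)(C)C | intermediate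
22 | 4-{[3-({[tert-butyl(dimethyl)silyl]oxy}methyl)-2-hydroxy-4-methoxy-6-methylbenzoyl]oxy}-2-hydroxy-3,6-dimethylbenzoic acid | COc1cc(C)c(C(=O)Oc2cc(C)c(C(=O)O)c(O)c2C)c(O)c1CO[Si](C)(C)C(C)(C)C | intermediate
23 | 3-alpha-hydroxybarbatic acid | COc1cc(C)c(C(=O)Oc2cc(C)c(C(=O)O)c(O)c2C)c(O)c1CO | target

**Totals**
Total step count: 12. Longest linear sequence: 10 steps (steps 1–7, 10, 11, 12).

**Steps most likely to fail**

Step 10 (key step).
- Light may isomerize the (E) alkene, after which the ketene closes onto the ester carbonyl oxygen.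
- The first ketene–alkyne adduct may close at the ester-bearing carbon instead of the ketene alpha carbon, which would put the alkyne carbons between C2 and C1.
- The newly formed phenol may be acylated by ketene still present.
- Fallback, from phenol 6 back to target 23: the ring synthesis is given up and the depside ester is made by classical acylation of 6 with a ring A acid. Bought 2-hydroxy-4-methoxy-6-methylbenzoic acid F1 would be esterified (BnBr, KHCO3, DMF) to benzyl 2-hydroxy-4-methoxy-6-methylbenzoate F2. Formylation at C3, the only free position ortho to the phenol (MgCl2, Et3N, paraformaldehyde, MeCN, reflux), would give benzyl 3-formyl-2-hydroxy-4-methoxy-6-methylbenzoate F3, and hydrogenolysis (H2, Pd/C, EtOAc) would give 3-formyl-2-hydroxy-4-methoxy-6-methylbenzoic acid F4. Esterification of F4 with 6 through the mixed trifluoroacetic anhydride (TFAA, toluene, rt) should give benzyl 2-(benzyloxy)-4-[(3-formyl-2-hydroxy-4-methoxy-6-methylbenzoyl)oxy]-3,6-dimethylbenzoate F5. Hydrogenolysis of both benzyl groups, which a phenol-chelated aryl aldehyde should tolerate, would give 4-[(3-formyl-2-hydroxy-4-methoxy-6-methylbenzoyl)oxy]-2-hydroxy-3,6-dimethylbenzoic acid F6, and NaBH4 (THF/water, 0 °C) would reduce the aldehyde to the hydroxymethyl group of 23.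

Step 7 (diazo transfer).
- The lithium enolate may add in conjugate fashion to the acceptor alkene of a second molecule.
- Deprotonation at the C3 methyl may be followed by expulsion of the aryloxide.
- Lithium trifluoroethoxide may exchange with the aryl ester.
- Fallback, from butane-2,3-dione 8 back to diazo ketone 12: the diazo group is installed before the aryl ester exists. Commercial methyl (triphenylphosphoranylidene)acetate and 8 would give methyl (E)-3-methyl-4-oxopent-2-enoate F7. The same two-stage diazo transfer, through methyl (E)-7,7,7-trifluoro-3-methyl-4,6-dioxohept-2-enoate F8, would give methyl (E)-5-diazo-3-methyl-4-oxopent-2-enoate F9. LiOH (THF/water, 0 °C) and acidification to pH 4 would give (E)-5-diazo-3-methyl-4-oxopent-2-enoic acid F10, and carbodiimide esterification (EDC, DMAP, CH2Cl2, 0 °C) with phenol 6 would give 12.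

Step 6 (phenol addition and Wittig reaction).
- Olefination of the ketone by the weakly nucleophilic aryl ester ylide may be slow.
- The ylide may lose aryloxide again on prolonged heating.
- The second carbonyl may also be olefinated, and some (Z) isomer may form.
- Fallback, from butane-2,3-dione 8 back to enone ester 10: the alkene is made first and the aryl ester afterwards. Commercial tert-butyl (triphenylphosphoranylidene)acetate and 8 would give tert-butyl (E)-3-methyl-4-oxopent-2-enoate F11, purified to the (E) isomer. TFA in CH2Cl2 would give (E)-3-methyl-4-oxopent-2-enoic acid F12, and Steglich esterification (DCC, DMAP, CH2Cl2) with phenol 6 would give 10.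

**Further compounds**
F1 | step 10 | 2-hydroxy-4-methoxy-6-methylbenzoic acid (bought) | COc1cc(C)c(C(=O)O)c(O)c1
F2 | step 10 | benzyl 2-hydroxy-4-methoxy-6-methylbenzoate | COc1cc(C)c(C(=O)OCc2ccccc2)c(O)c1
F3 | step 10 | benzyl 3-formyl-2-hydroxy-4-methoxy-6-methylbenzoate | COc1cc(C)c(C(=O)OCc2ccccc2)c(O)c1C=O
F4 | step 10 | 3-formyl-2-hydroxy-4-methoxy-6-methylbenzoic acid | COc1cc(C)c(C(=O)O)c(O)c1C=O
F5 | step 10 | benzyl 2-(benzyloxy)-4-[(3-formyl-2-hydroxy-4-methoxy-6-methylbenzoyl)oxy]-3,6-dimethylbenzoate | COc1cc(C)c(C(=O)Oc2cc(C)c(C(=O)OCc3ccccc3)c(OCc3ccccc3)c2C)c(O)c1C=O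
F6 | step 10 | 4-[(3-formyl-2-hydroxy-4-methoxy-6-methylbenzoyl)oxy]-2-hydroxy-3,6-dimethylbenzoic acid | COc1cc(C)c(C(=O)Oc2cc(C)c(C(=O)O)c(O)c2C)c(O)c1C=O
F7 | step 7 | methyl (E)-3-methyl-4-oxopent-2-enoate | CC(=O)/C(C)=C/C(=O)OC
F8 | step 7 | methyl (E)-7,7,7-trifluoro-3-methyl-4,6-dioxohept-2-enoate | O=C(CC(=O)/C(C)=C/C(=O)OC)C(F)(F)F
F9 | step 7 | methyl (E)-5-diazo-3-methyl-4-oxopent-2-enoate | [N-]=[N+]=CC(=O)/C(C)=C/C(=O)OC
F10 | step 7 | (E)-5-diazo-3-methyl-4-oxopent-2-enoic acid | [N-]=[N+]=CC(=O)/C(C)=C/C(=O)O
F11 | step 6 | tert-butyl (E)-3-methyl-4-oxopent-2-enoate | CC(=O)/C(C)=C/C(=O)OC(C)(C)C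
F12 | step 6 | (E)-3-methyl-4-oxopent-2-enoic acid | CC(=O)/C(C)=C/C(=O)O
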